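The route rests on disconnecting ring B (C6–C11) at C9–C10 and C7–C8. Its C10 ketone lies β to the spiro atom C6 and next to the substituted C9, so ring B is a 3-spirocyclobutanone (C10, C11, C6, C7) enlarged by a two-carbon alkyne unit (C8, C9). C6 is stereogenic only through the choice of the CH2–CO bond that is cut. One nickel(0)-catalysed, ligand-controlled alkyne insertion therefore closes ring B, forms both bonds and sets C6. Its precursor is an achiral cyclobutanone spiro-fused to ring A, held as the C1-methyl enone ethylene ketal from ketoisophorone, and a silyl-capped propargyl ether.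

Key step: step 6

Numbering used throughout (skeleton numbering, not IUPAC lowest locants): ring A is C1(=C14H2)–C2H2–C3H(OH)–C4H(Br)–C5Me2–C6; ring B is C6–C7H2–C8H2–C9(OH)(C15H2Cl)–C10(=O)–C11H2.

The enantiomer of the BINOL-derived phosphoramidite that gives the (6R) product 10 is chosen by trial.

Remark: the CIP label at C6 alternates between R and S along the route only because substituent priorities change; the arrangement set in step 6 is never touched.

**Step 1**
Reactants: 1 ketoisophorone
Product: 2 ketoisophorone C4 ethylene ketal (7,9,9-trimethyl-1,4-dioxaspiro[4.5]dec-6-en-8-one)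
Conditions: HOCH2CH2OH, p-TsOH (cat.), toluene, reflux, Dean–Stark
Reagents that add atoms: ethylene glycol, OCCO
Why: Acid-catalysed ketalisation takes the carbonyl remote from the gem-dimethyl group (future C3), because the other carbonyl is flanked by CMe2 and the methyl-bearing alkene carbon.

**Step 2**
Reactants: 2 ketoisophorone C4 ethylene ketal
Product: 3 diene ketal (7,9,9-trimethyl-8-methylidene-1,4-dioxaspiro[4.5]dec-6-ene)
Conditions: Ph3PCH3Br, KOtBu, toluene, 90 °C
Reagents that add atoms: methyltriphenylphosphonium bromide, C[P+](c1ccccc1)(c1ccccc1)c1ccccc1.[Br-]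
Why: Wittig methylenation: the carbonyl is hindered but has no α-hydrogen on either side, so the unstabilised ylide at elevated temperature adds 1,2 and gives the exocyclic alkene of a cross-conjugated diene.

**Step 3**
Reactants: 3 diene ketal; 4 trichloroacetyl chloride
Product: 6 racemic 2,2-dichloro spirocyclobutanone ketal, via dichloroketene 5 (not isolated)
Conditions: Zn–Cu, POCl3, Et2O, rt, sonication
Reagents that add atoms: none
Why: Thermal [2+2] cycloaddition of dichloroketene (from zinc dechlorination of 4) to the unhindered terminal alkene, the ketene carbonyl carbon bonding to the CH2 terminus so that CCl2 sits on the ring carbon; POCl3 sequesters ZnCl2 and spares the allylic ketal, and the racemic spiro centre loses its stereogenicity in step 4.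

**Step 4**
Reactants: 6 racemic 2,2-dichloro spirocyclobutanone ketal
Product: 7 achiral spirocyclobutanone ketal (5,13,13-trimethyl-8,11-dioxadispiro[3.2.4^7.2^4]tridec-5-en-2-one)
Conditions: Zn, NH4Cl, MeOH, rt
Reagents that add atoms: none
Why: Zinc-mediated reductive dechlorination of the α,α-dichloro ketone under buffered conditions leaves ketal and alkene intact and makes the two ring CH2–CO arms equivalent.

**Step 5**
Reactants: 8 3-(trimethylsilyl)prop-2-yn-1-ol
Product: 9 tert-butyldimethyl{[3-(trimethylsilyl)prop-2-yn-1-yl]oxy}silane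
Conditions: TBSCl, imidazole, CH2Cl2, 0 °C to rt
Reagents that add atoms: tert-butyldimethylsilyl chloride, CC(C)(C)[Si](C)(C)Cl
Why: Imidazole-promoted silylation of the primary propargylic alcohol; the C-silyl group is untouched.

**Step 6**
Reactants: 7 achiral spirocyclobutanone ketal; 9 silyl alkyne
Product: 10 (6R)-9-[(tert-butyldimethylsilyloxy)methyl]-1,5,5-trimethyl-8-(trimethylsilyl)spiro[5.5]undeca-1,8-diene-3,10-dione 3-ethylene ketal
Conditions: Ni(cod)2 (10 mol%), BINOL-derived phosphoramidite (20 mol%, the one enantiomer that gives 10), 9 (1.5 equiv, slow addition), toluene, 60 °C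
Reagents that add atoms: none
Why: Proposed new method: Ni(0) couples the cyclobutanone carbonyl and the alkyne by oxidative cyclisation to an oxanickelacyclopentene with the C10–C9 bond at the non-silylated alkyne carbon, strain-driven β-carbon elimination opens the four-membered ring to a seven-membered nickelacycle, and reductive elimination forms C7–C8. The closest known reaction types are the racemic Ni(0)/phosphine intermolecular alkyne insertion into 3,3-disubstituted cyclobutanones and the ligand-controlled enantioselective intramolecular C–C activation of cyclobutanones. Ring B is closed as a formal [4+2] two-carbon ring expansion of the cyclobutanone, not by cyclisation of an open chain. C6 is set by the chiral ligand on nickel, which selects which of the two enantiotopic C(O)–CH2 bonds undergoes β-carbon elimination; the two arms differ through their ring A neighbours, the sp3 CMe2 carbon C5 and the sp2 carbon C1. The required regiochemistry (silicon on C8, oxygenated carbon on C9) follows from the preference of silyl alkynes to place silicon on the nickel-bound carbon, and the ketal and the trisubstituted alkene are spectators.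

**Step 7**
Reactants: 10 key-step spiro dienone
Product: 13 (6S)-9-(hydroxymethyl)-1,5,5-trimethylspiro[5.5]undeca-1,8-diene-3,10-dione 3-ethylene ketal, via vinylsilane alcohol 11 (not isolated), via trimethylsilyl ether 12 (not isolated)
Conditions: TBAF·3H2O (3 equiv), THF, 0 °C to rt
Reagents that add atoms: none
Why: Fluoride-induced desilylation: cleavage of the O–TBS ether frees an alkoxide cis to silicon across C8=C9, which relays the trimethylsilyl group from C8 to oxygen (1,4 C→O silyl shift, Brook type) with protonation of C8, after which fluoride removes the O–TMS group; ketal and C6 are unaffected.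

**Step 8**
Reactants: 13 hydroxymethyl enone ketal
Product: 15 (6S,9R)-9-hydroxy-9-(hydroxymethyl)-1,5,5-trimethylspiro[5.5]undec-1-ene-3,10-dione 3-ethylene ketal, via hydroperoxide 14 (not isolated)
Conditions: Mn(dpm)3 (5 mol%), PhSiH3, O2 (1 atm), iPrOH/CH2Cl2, 0 °C; then P(OEt)3
Reagents that add atoms: dioxygen, O=O
Why: Mukaiyama-type manganese-hydride/O2 hydration of the enone (hydrogen-atom transfer to C8, O2 capture by the α-keto C9 radical, phosphite reduction of the hydroperoxide), faster than at the hindered isolated C1=C2 alkene; C9 is set by O2 adding axially to the ring B half-chair on the face opposite the axial ring A carbon C1 (C5 equatorial), which puts the C9 oxygen cis to C5.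

**Step 9**
Reactants: 15 dihydroxy ketone ketal
Product: 17 (6S,9R)-9,15-epoxy ketone ketal (oxirane spiro-fused at C9), via primary mesylate 16 (not isolated)
Conditions: MsCl, Et3N, CH2Cl2, −20 °C; then K2CO3, MeOH, 0 °C
Reagents that add atoms: none
Why: Selective mesylation of the primary alcohol and intramolecular Williamson etherification by the tertiary α-ketol oxygen give the spiro epoxide without breaking any bond to C9, so its configuration is kept.

**Step 10**
Reactants: 17 epoxy ketone ketal
Product: 19 (6S,9S)-9-(chloromethyl)-9-hydroxy-1,5,5-trimethylspiro[5.5]undec-1-ene-3,10-dione, via chlorohydrin ketal 18 (not isolated)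
Conditions: conc. HCl, THF, 0 °C to rt
Reagents that add atoms: hydrogen chloride, Cl; water, O
Why: Acid-promoted epoxide opening by chloride at the primary carbon C15 (SN2; the tertiary α-keto carbon C9 does not ionise, so C9 is retained) with hydrolysis of the allylic ketal in the same pot.

**Step 11**
Reactants: 19 chlorohydrin enedione
Product: 21 (4R,6R,9S)-4-bromo-9-(chloromethyl)-9-hydroxy-1,5,5-trimethylspiro[5.5]undec-1-ene-3,10-dione, via boron dienolate 20 (not isolated)
Conditions: Bu2BOTf (2.3 equiv), Et3N (3 equiv), CH2Cl2, −78 to 0 °C; NBS, −78 °C; pH 7 buffer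
Reagents that add atoms: N-bromosuccinimide, O=C1CCC(=O)N1Br
Why: Boron-mediated soft enolisation followed by NBS bromination of the boron enolate: the boron triflate binds the more basic, less hindered conjugated C3 carbonyl (C10 is flanked by fully substituted C9 and deactivated by the α-oxygen) and the amine removes the α′ hydrogen at C4; C4 can equilibrate through the enol to the equatorial bromide cis to C11, which avoids a syn-axial Br/C7 contact in the ring A conformer that keeps C14 beside the flat C10 carbonyl.

**Step 12**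
Reactants: 21 bromo enone
Product: 23 (4R,6R,9S)-4-bromo-9-(chloromethyl)-9-hydroxy-5,5-dimethyl-1-methylidenespiro[5.5]undecane-3,10-dione, via silyl dienol ether 22 (not isolated)
Conditions: TMSOTf (3 equiv), Et3N (4 equiv), CH2Cl2, 0 °C to rt; then aq. oxalic acid, THF, 0 °C
Reagents that add atoms: none
Why: Deconjugation through an extended dienol ether: silylation under equilibrating conditions removes a C14 hydrogen to give the linear 1-silyloxy diene (the alternative enol ether would crowd Br, OSi and CMe2 on one tetrasubstituted alkene), and mild acid protonates it kinetically at the α-carbon C2, releasing the β,γ-unsaturated ketone with the exocyclic C1=C14 alkene and freeing the C9 hydroxyl; C4 is not touched.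

**Step 13**
Reactants: 23 β,γ-unsaturated bromo ketone
Product: 24 target, (3S,4R,6R,9S)-4-bromo-9-(chloromethyl)-3,9-dihydroxy-5,5-dimethyl-1-methylidenespiro[5.5]undecan-10-one
Conditions: NaBH4, MeOH/CH2Cl2 (1:1), −78 °C
Reagents that add atoms: none
Why: Chemo- and diastereoselective borohydride reduction: the α-bromo ketone at C3 is much more electrophilic than the C10 ketone (axial face blocked by C14, other side fully substituted C9), and hydride attacks C3 from the equatorial side because the axial C5 methyl blocks axial attack, giving the axial C3–OH cis to the equatorial C4–Br.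

**Compound list**

1 | ketoisophorone (2,6,6-trimethylcyclohex-2-ene-1,4-dione) | CC1=CC(=O)CC(C)(C)C1=O | starting material
2 | 7,9,9-trimethyl-1,4-dioxaspiro[4.5]dec-6-en-8-one | CC1=CC2(OCCO2)CC(C)(C)C1=O | intermediate
3 | 7,9,9-trimethyl-8-methylidene-1,4-dioxaspiro[4.5]dec-6-ene | C=C1C(C)=CC2(OCCO2)CC1(C)C | intermediate
4 | trichloroacetyl chloride | O=C(Cl)C(Cl)(Cl)Cl | starting material
5 | dichloroketene | O=C=C(Cl)Cl | intermediate
6 | rac-1,1-dichloro-5,13,13-trimethyl-8,11-dioxadispiro[3.2.4^7.2^4]tridec-5-en-2-one | O=C1CC2(C1(Cl)Cl)C(C)=CC3(OCCO3)CC2(C)C | intermediate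
7 | 5,13,13-trimethyl-8,11-dioxadispiro[3.2.4^7.2^4]tridec-5-en-2-one (achiral 3-spirocyclobutanone) | O=C1CC2(C1)C(C)=CC3(OCCO3)CC2(C)C | intermediate
8 | 3-(trimethylsilyl)prop-2-yn-1-ol | C[Si](C)(C)C#CCO | starting material
9 | tert-butyldimethyl{[3-(trimethylsilyl)prop-2-yn-1-yl]oxy}silane | C[Si](C)(C)C#CCO[Si](C)(C)C(C)(C)C | intermediate
10 | (6R)-9-[(tert-butyldimethylsilyloxy)methyl]-1,5,5-trimethyl-8-(trimethylsilyl)spiro[5.5]undeca-1,8-diene-3,10-dione 3-ethylene ketal | CC1=CC3(OCCO3)CC(C)(C)[C@@]12CC([Si](C)(C)C)=C(CO[Si](C)(C)C(C)(C)C)C(=O)C2 | intermediate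
11 | (6R)-9-(hydroxymethyl)-1,5,5-trimethyl-8-(trimethylsilyl)spiro[5.5]undeca-1,8-diene-3,10-dione 3-ethylene ketal | CC1=CC3(OCCO3)CC(C)(C)[C@@]12CC([Si](C)(C)C)=C(CO)C(=O)C2 | intermediate
12 | (6S)-1,5,5-trimethyl-9-[(trimethylsilyloxy)methyl]spiro[5.5]undeca-1,8-diene-3,10-dione 3-ethylene ketal | CC1=CC3(OCCO3)CC(C)(C)[C@@]12CC=C(CO[Si](C)(C)C)C(=O)C2 | intermediate
13 | (6S)-9-(hydroxymethyl)-1,5,5-trimethylspiro[5.5]undeca-1,8-diene-3,10-dione 3-ethylene ketal | CC1=CC3(OCCO3)CC(C)(C)[C@@]12CC=C(CO)C(=O)C2 | intermediate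
14 | (6S,9R)-9-hydroperoxy-9-(hydroxymethyl)-1,5,5-trimethylspiro[5.5]undec-1-ene-3,10-dione 3-ethylene ketal | CC1=CC3(OCCO3)CC(C)(C)[C@@]12CC[C@@](OO)(CO)C(=O)C2 | intermediate
15 | (6S,9R)-9-hydroxy-9-(hydroxymethyl)-1,5,5-trimethylspiro[5.5]undec-1-ene-3,10-dione 3-ethylene ketal | CC1=CC3(OCCO3)CC(C)(C)[C@@]12CC[C@@](O)(CO)C(=O)C2 | intermediate
16 | (6S,9R)-9-hydroxy-9-[(methanesulfonyloxy)methyl]-1,5,5-trimethylspiro[5.5]undec-1-ene-3,10-dione 3-ethylene ketal | CC1=CC3(OCCO3)CC(C)(C)[C@@]12CC[C@@](O)(COS(C)(=O)=O)C(=O)C2 | intermediate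
17 | (6S,9R)-9,15-epoxy-1,5,5-trimethylspiro[5.5]undec-1-ene-3,10-dione 3-ethylene ketal (oxirane spiro at C9) | CC1=CC3(OCCO3)CC(C)(C)[C@@]12CC[C@@]4(CO4)C(=O)C2 | intermediate
18 | (6S,9S)-9-(chloromethyl)-9-hydroxy-1,5,5-trimethylspiro[5.5]undec-1-ene-3,10-dione 3-ethylene ketal | CC1=CC3(OCCO3)CC(C)(C)[C@@]12CC[C@@](O)(CCl)C(=O)C2 | intermediate
19 | (6S,9S)-9-(chloromethyl)-9-hydroxy-1,5,5-trimethylspiro[5.5]undec-1-ene-3,10-dione | CC1=CC(=O)CC(C)(C)[C@@]12CC[C@@](O)(CCl)C(=O)C2 | intermediate
20 | C3 O-dibutylboryl dienolate (C3=C4) and C9 O-dibutylborinate of 19, configured at C6 and C9 as in 19 | CC1=CC(OB(CCCC)CCCC)=CC(C)(C)[C@@]12CC[C@@](OB(CCCC)CCCC)(CCl)C(=O)C2 | intermediate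
21 | (4R,6R,9S)-4-bromo-9-(chloromethyl)-9-hydroxy-1,5,5-trimethylspiro[5.5]undec-1-ene-3,10-dione | CC1=CC(=O)[C@H](Br)C(C)(C)[C@@]12CC[C@@](O)(CCl)C(=O)C2 | intermediate
22 | (4R,6R,9S)-4-bromo-9-(chloromethyl)-5,5-dimethyl-1-methylidene-3,9-bis(trimethylsilyloxy)spiro[5.5]undec-2-en-10-one | C=C1C=C(O[Si](C)(C)C)[C@H](Br)C(C)(C)[C@@]12CC[C@@](O[Si](C)(C)C)(CCl)C(=O)C2 | intermediate
23 | (4R,6R,9S)-4-bromo-9-(chloromethyl)-9-hydroxy-5,5-dimethyl-1-methylidenespiro[5.5]undecane-3,10-dione | C=C1CC(=O)[C@H](Br)C(C)(C)[C@@]12CC[C@@](O)(CCl)C(=O)C2 | intermediate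
24 | (3S,4R,6R,9S)-4-bromo-9-(chloromethyl)-3,9-dihydroxy-5,5-dimethyl-1-methylidenespiro[5.5]undecan-10-one (IUPAC: (3S,6R,8R,9S)-8-bromo-3-(chloromethyl)-3,9-dihydroxy-7,7-dimethyl-11-methylidenespiro[5.5]undecan-2-one) | C=C1C[C@H](O)[C@H](Br)C(C)(C)[C@@]12CC[C@@](O)(CCl)C(=O)C2 | target

**Step count and risks**

Total steps: 13. Longest linear sequence: 12 (steps 1–4 and 6–13 from ketoisophorone); the alkyne arm is one step.

Steps most likely to fail:

1. Step 6. The ligand may discriminate poorly between the two enantiotopic C(O)–CH2 bonds, or insertion may be slow at the congested spiro centre so that alkyne oligomerisation takes over. Fallback, setting out from 7 and 9: the known racemic variant (Ni(cod)2, PCy3, toluene, 100 °C) should give the racemic spiro dienone F1. Reagent-controlled oxazaborolidine (CBS)/catecholborane reduction of the C10 carbonyl then converts the two enantiomers into diastereomeric allylic alcohols, the (6R,10S)-alcohol F2 and the (6S,10S)-alcohol F3, which are separated on silica. MnO2 oxidation of F2 returns to 10.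

2. Step 12. Enolisation may occur toward C4 instead of C14, so that hydrolysis only returns the conjugated bromo enone, or the β,γ-ketone may reconjugate during hydrolysis. Fallback, setting out from 21: a second boron-enolate bromination (Bu2BOTf, Et3N; NBS) should give the 4,4-dibromo enone F4, which has no C4 hydrogen. Silylation (TMSOTf, Et3N) can then only give the extended bis-silyl dienol ether F5, and mild aqueous acid should give the β,γ-unsaturated gem-dibromo ketone F6. Selective mono-debromination with diethyl phosphite/Et3N (bromophilic attack, axial protonation of the bromo enolate leaving bromine equatorial) returns to 23.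

3. Step 11. The C10 ketone may enolise competitively and be brominated at C11, or bromine may be delivered to the wrong face of C4 without equilibration. Fallback, setting out from 17: NaBH4 reduction temporarily removes the competing carbonyl and should give the C10 epoxy alcohol F7. PPTS in wet acetone unveils the ring A enone in the epoxy alcohol enone F8. Kinetic deprotonation with LDA (2.2 equiv) and TMSCl gives the cross-conjugated bis-silyl dienol ether F9, in which only C4 can have been deprotonated. NBS then gives the bromo enone alcohol F10, Dess–Martin oxidation restores the C10 ketone in the bromo enone epoxy ketone F11, and HCl in THF opens the epoxide to return to 21.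

**Further compounds**

F1 | step 6 | racemic 9-[(tert-butyldimethylsilyloxy)methyl]-1,5,5-trimethyl-8-(trimethylsilyl)spiro[5.5]undeca-1,8-diene-3,10-dione 3-ethylene ketal | CC1=CC3(OCCO3)CC(C)(C)C12CC([Si](C)(C)C)=C(CO[Si](C)(C)C(C)(C)C)C(=O)C2
F2 | step 6 | (6R,10S)-allylic alcohol from C10 reduction of 10 | CC1=CC3(OCCO3)CC(C)(C)[C@@]12CC([Si](C)(C)C)=C(CO[Si](C)(C)C(C)(C)C)[C@@H](O)C2
F3 | step 6 | (6S,10S)-allylic alcohol from C10 reduction of ent-10 | CC1=CC3(OCCO3)CC(C)(C)[C@]12CC([Si](C)(C)C)=C(CO[Si](C)(C)C(C)(C)C)[C@@H](O)C2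
F4 | step 12 | 4,4-dibromo-9-(chloromethyl)-9-hydroxy-1,5,5-trimethylspiro[5.5]undec-1-ene-3,10-dione, C6 and C9 as in 21 | CC1=CC(=O)C(Br)(Br)C(C)(C)[C@@]12CC[C@@](O)(CCl)C(=O)C2
F5 | step 12 | 4,4-dibromo-9-(chloromethyl)-5,5-dimethyl-1-methylidene-3,9-bis(trimethylsilyloxy)spiro[5.5]undec-2-en-10-one, C6 and C9 as in 21 | C=C1C=C(O[Si](C)(C)C)C(Br)(Br)C(C)(C)[C@@]12CC[C@@](O[Si](C)(C)C)(CCl)C(=O)C2
F6 | step 12 | 4,4-dibromo-9-(chloromethyl)-9-hydroxy-5,5-dimethyl-1-methylidenespiro[5.5]undecane-3,10-dione, C6 and C9 as in 21 | C=C1CC(=O)C(Br)(Br)C(C)(C)[C@@]12CC[C@@](O)(CCl)C(=O)C2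
F7 | step 11 | 9,15-epoxy-10-hydroxy-1,5,5-trimethylspiro[5.5]undec-1-en-3-one ethylene ketal, C10–OH axial and trans to the epoxide oxygen | CC1=CC3(OCCO3)CC(C)(C)[C@@]12CC[C@@]4(CO4)[C@@H](O)C2
F8 | step 11 | 9,15-epoxy-10-hydroxy-1,5,5-trimethylspiro[5.5]undec-1-en-3-one, configured as F7 | CC1=CC(=O)CC(C)(C)[C@@]12CC[C@@]4(CO4)[C@@H](O)C2
F9 | step 11 | 9,15-epoxy-1,5,5-trimethyl-3,10-bis(trimethylsilyloxy)spiro[5.5]undeca-1,3-diene, configured as F7 | CC1=CC(O[Si](C)(C)C)=CC(C)(C)[C@@]12CC[C@@]4(CO4)[C@@H](O[Si](C)(C)C)C2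
F10 | step 11 | 4-bromo-9,15-epoxy-10-hydroxy-1,5,5-trimethylspiro[5.5]undec-1-en-3-one, C4 as in 21 | CC1=CC(=O)[C@H](Br)C(C)(C)[C@@]12CC[C@@]4(CO4)[C@@H](O)C2
F11 | step 11 | 4-bromo-9,15-epoxy-1,5,5-trimethylspiro[5.5]undec-1-ene-3,10-dione, C4 as in 21 | CC1=CC(=O)[C@H](Br)C(C)(C)[C@@]12CC[C@@]4(CO4)C(=O)C2
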